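- As the chemist holding the teal and blue runs, I had to say what a flask between them would show.

| flask | starting material | partner | remark | time |
|---|---|---|---|---|
| teal | 0.50 M | 0.70 equiv | run made earlier |  |
| blue | 0.50 M | 1.6 equiv | run made earlier |  |
| flask | 0.50 M | 1.05 equiv |  | 40 min |

| run | time / min | side product / % | target / % | starting material / % |
|---|---|---|---|---|
| teal | 6.00 | 6.1 | 5.5 | 43.6 |
| teal | 12.0 | 6.7 | 8.9 | 21.1 |
| teal | 20.0 | 7.0 | 9.7 | 5.8 |
| teal | 25.0 | 5.4 | 11.8 | 3.6 |
| blue | 2.00 | 6.1 | 2.7 | 72.6 |
| blue | 4.00 | 10.5 | 7.0 | 55.8 |
| blue | 10.0 | 13.2 | 16.0 | 25.4 |
| blue | 25.0 | 11.6 | 17.4 | 3.1 |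

(readings scatter by 1 percentage point)



1. ratio of side product to target at 1.5 min
2. ratio of side product to target at 8.0 min
3. ratio of side product to target at 40 min
4. which of side product and target there is more of at 40 min

- I drew the curve of side product over target from its start: at the first blue reading, 2.00 min, the ratio stood at 2.26, so I expected well above two at 1.5 min, and by interpolation the two lines crossed at 7.33 min in the blue run, which put the ratio just below one at 8.0 min.
- Then came the knee: blue side product plus target read 29.2% at 10.0 min and 29.0% at 25.0 min, though 25.4% of starting material still stood at the earlier time, and since starting material fell at 0.131 min⁻¹ in the teal run and 0.137 min⁻¹ in the blue run, I took partner's concentration to be what the products followed.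
- So the curve had to reach a level: summing each product over a run's last two readings gave 0.577 for the teal run and 0.743 for the blue run, and interpolating linearly in partner charge gave 0.641 for the flask, which I carried as the frozen ratio, side product over target once both have stopped growing, with target ahead at 40 min.
- The forecast gave 2.5, 1 and 0.45, with target ahead, and its last value lay below mine, on the ground that “Side product forms preferentially, then slowly converts to target or is lost”.
- The flask gave 2.73, 0.743 and 0.651, with target ahead at 13.7% against 8.92%, and its lines crossed at 4.85 min, earlier than my 7.33 min.

    partner → decomposed reagent (k = 0.00440 s⁻¹)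
    target → over-reaction product (k = 3.60 × 10⁻⁶ s⁻¹)
    starting material ⇌ intermediate A (K = 1.80, k = 0.00260 s⁻¹)
    partner + intermediate A → side product (k = 0.00920 M⁻¹ s⁻¹)
    intermediate A → intermediate B (k = 0.00860 s⁻¹)
    partner + intermediate B → target (k = 0.0140 M⁻¹ s⁻¹)

- In the flask partner was down to 0.0114% of its own charge at 20.0 min, and target and side product read 13.8% and 8.92% at that time and 13.7% and 8.92% at 40.0 min, against my frozen ratio of 0.641. The run without the step from partner to decomposed reagent ended at 0.375 instead of 0.651, so that decomposition held the ratio up. The neighbour flask with 2.60 equiv of partner, for which the same line gave 0.927, ended at 0.821, with 55.6% of intermediate B.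

The readings come from a simulation with made-up constants, noise included.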